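**Retrosynthetic overview**

1. Ring A is numbered as a benzaldehyde: C1 (CHO), C2 (OH), C3 (H), C4 (OMe), C5 (OH), C6 (2-acetoxytridecyl chain). The strategy rests on the segment C2–C3–C4–C5, which carries oxygen on C2, C4 and C5 with the C2 and C5 oxygens para. This segment is a 2,4-dioxygenated furan whose ring oxygen becomes the C5 hydroxyl, and C1/C6 are the two carbons of an alkyne.
2. Last disconnection: C1–C2 and C5–C6, by [4+2] cycloaddition of 4-methoxy-2-(trimethylsilyloxy)furan to (R)-5-acetoxyhexadec-2-ynal, opening of the oxygen bridge and aromatisation. Ring A is the only ring and is formed last.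
3. The ynal comes from (R)-2-undecyloxirane and lithiated 3,3-diethoxyprop-1-yne (C3–C4 bond of the ynal), then acetylation and acetal hydrolysis. The epoxide comes from 1-tridecene by epoxidation and hydrolytic kinetic resolution, which sets the only stereocentre.
4. The siloxyfuran comes from methyl tetronate by deprotonation at C5 and O-silylation.

Key step: step 7

Remark: in step 2 the (R,R) enantiomer of the cobalt salen catalyst is taken to hydrolyse the S enantiomer of a 2-alkyloxirane and to leave the R epoxide; should the recovered epoxide prove to be S, the (S,S) catalyst is used with no other change.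

**Route**

Step 1
Reactants: 1 1-tridecene
Product: 2 rac-2-undecyloxirane (1,2-epoxytridecane)
Conditions: mCPBA, CH2Cl2, 0 °C → rt
Reagents that add atoms: mCPBA (3-chloroperoxybenzoic acid), OOC(=O)c1cccc(Cl)c1
Why: Prilezhaev epoxidation, a concerted oxygen transfer from the peracid to the monosubstituted alkene, should give the racemic terminal epoxide and touches nothing else in the hydrocarbon.

Step 2
Reactants: 2 rac-2-undecyloxirane
Product: 3 (R)-2-undecyloxirane
Conditions: (R,R)-(salen)Co(OAc) (0.5 mol%; salen = N,N'-bis(3,5-di-tert-butylsalicylidene)cyclohexane-1,2-diamine dianion, trivalent cobalt), H2O (0.55 equiv), THF, 0 °C → rt; epoxide separated from the diol by distillation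
Reagents that add atoms: none
Why: In the Jacobsen hydrolytic kinetic resolution the chiral cobalt salen complex activates both epoxide and water and hydrolyses the S enantiomer much faster, so the unreacted R epoxide should be recovered in high enantiomeric purity, and this step sets the only stereocentre of the target.

Step 3
Reactants: 3 (R)-2-undecyloxirane; 4 3,3-diethoxyprop-1-yne
Product: 6 (R)-1,1-diethoxyhexadec-2-yn-5-ol, via lithium acetylide 5 (not isolated)
Conditions: 4 (1.5 equiv), n-BuLi, THF, −78 °C; BF3·OEt2, then 3, −78 °C; aq. NH4Cl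
Reagents that add atoms: none
Why: In the Yamaguchi–Hirao alkynylation the BF3-activated epoxide is opened by the lithium acetylide in an SN2 attack at the unsubstituted CH2, so no bond to the stereocentre is made or broken and the carbinol carbon stays R (the descriptor is unchanged because the propargylic CH2 still outranks the undecyl chain).

Step 4
Reactants: 6 (R)-1,1-diethoxyhexadec-2-yn-5-ol
Product: 7 (R)-1,1-diethoxyhexadec-2-yn-5-yl acetate
Conditions: Ac2O, pyridine, DMAP (cat.), CH2Cl2, 0 °C → rt
Reagents that add atoms: acetic anhydride, CC(=O)OC(C)=O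
Why: DMAP-catalysed O-acylation of the secondary alcohol proceeds with retention at carbon under basic conditions that leave the diethyl acetal intact.

Step 5
Reactants: 7 (R)-1,1-diethoxyhexadec-2-yn-5-yl acetate
Product: 8 (R)-5-acetoxyhexadec-2-ynal
Conditions: TFA–H2O (1:1), CH2Cl2, 0 °C → rt; used without storage
Reagents that add atoms: water, O
Why: Acid-catalysed acetal hydrolysis runs through the propargylic oxocarbenium ion, and since no base is present the product (acidic C4 protons, beta-acetoxy leaving group) should neither isomerise to an allene nor eliminate acetic acid, while the secondary acetate withstands aqueous TFA at this temperature.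

Step 6
Reactants: 9 methyl tetronate (4-methoxyfuran-2(5H)-one)
Product: 11 4-methoxy-2-(trimethylsilyloxy)furan, via lithium dienolate 10 (not isolated)
Conditions: LDA, THF, −78 °C; Me3SiCl, −78 → 0 °C; pentane, filtration under Ar, bulb-to-bulb distillation; used at once
Reagents that add atoms: chlorotrimethylsilane, C[Si](C)(C)Cl
Why: Kinetic deprotonation of the butenolide at C5 gives the aromatic 2-oxidofuran dienolate, which the hard electrophile Me3SiCl traps on oxygen (silyl dienol ether formation), and the work-up is non-aqueous because the product is hydrolysed by water.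

Step 7
Reactants: 8 (R)-5-acetoxyhexadec-2-ynal; 11 4-methoxy-2-(trimethylsilyloxy)furan
Product: 14 (R)-1-(2-formyl-3,6-dihydroxy-5-methoxyphenyl)tridecan-2-yl acetate (the target), via oxanorbornadiene adduct 12 (not isolated), via aryl trimethylsilyl ether 13 (not isolated)
Conditions: 11 (1.5–2 equiv), dry degassed CH2Cl2, 0 °C → rt, Ar; then 1 M HCl, THF, 0 °C
Reagents that add atoms: none
Why: In a normal-demand Diels–Alder reaction the electron-rich diene of 11 (furan C2–C5, most nucleophilic at C5, which is vinylogous to OSiMe3 and beta to the C4 methoxy group) adds to the electron-poor triple bond of 8, furan C5 bonding to the chain-bearing beta carbon and furan C2 to the formyl-bearing alpha carbon. This closes the carbocycle, the only ring of the target, by an intermolecular [4+2] cycloaddition as 7-oxanorbornadiene 12; should the addition be stepwise (vinylogous Mukaiyama–Michael attack, then 6-(enolexo)-exo-trig closure of the allenolate carbon on the silyloxy oxocarbenium carbon) the same adduct results. In 12 the bridgehead bearing OSiMe3 is a ketal carbon, so its bond to the bridging oxygen ionises to a silyloxy-stabilised cyclohexadienyl cation and loss of the proton from the other bridgehead aromatises the ring to 13, the bridge oxygen becoming the C5 hydroxyl; dilute acid then cleaves the aryl O–SiMe3 bond. The closest known reaction type is the cycloaddition of 2-silyloxy- and 2-alkoxyfurans with acetylenic esters, ketones and aldehydes, which opens in the same way to hydroquinone monoethers. No stereocentre is formed (the two bridgehead centres of 12 are lost on aromatisation), and the acetoxy-bearing carbon takes no part and stays R. The step needs regioselectivity (CHO beside the former furan C2 oxygen) and chemoselectivity (C≡C and not C=O as acceptor): the first is secured by the match of the most nucleophilic furan terminus C5 with the most electrophilic alkyne carbon, the second by the dry aprotic medium free of Lewis acid and fluoride, in which silyloxyfurans are normally inert to aldehyde carbonyls.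

**Compound list**

1 | 1-tridecene | C=CCCCCCCCCCCC | starting material
2 | rac-2-undecyloxirane | CCCCCCCCCCCC1CO1 | intermediate
3 | (R)-2-undecyloxirane | CCCCCCCCCCC[C@@H]1CO1 | intermediate
4 | 3,3-diethoxyprop-1-yne | C#CC(OCC)OCC | starting material
5 | lithium 3,3-diethoxyprop-1-yn-1-ide | [Li]C#CC(OCC)OCC | intermediate
6 | (R)-1,1-diethoxyhexadec-2-yn-5-ol | CCCCCCCCCCC[C@H](CC#CC(OCC)OCC)O | intermediate
7 | (R)-1,1-diethoxyhexadec-2-yn-5-yl acetate | CCCCCCCCCCC[C@H](CC#CC(OCC)OCC)OC(C)=O | intermediate
8 | (R)-5-acetoxyhexadec-2-ynal | CCCCCCCCCCC[C@H](CC#CC=O)OC(C)=O | intermediate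
9 | methyl tetronate (4-methoxyfuran-2(5H)-one) | COC1=CC(=O)OC1 | starting material
10 | lithium 4-methoxyfuran-2-olate | [Li]Oc1cc(OC)co1 | intermediate
11 | 4-methoxy-2-(trimethylsilyloxy)furan | COc1cc(O[Si](C)(C)C)oc1 | intermediate
12 | (2R)-1-[3-formyl-6-methoxy-4-(trimethylsilyloxy)-7-oxabicyclo[2.2.1]hepta-2,5-dien-2-yl]tridecan-2-yl acetate (both bridgehead epimers) | CCCCCCCCCCC[C@H](CC1=C(C=O)C2(O[Si](C)(C)C)C=C(OC)C1O2)OC(C)=O | intermediate
13 | (R)-1-[2-formyl-6-hydroxy-5-methoxy-3-(trimethylsilyloxy)phenyl]tridecan-2-yl acetate | CCCCCCCCCCC[C@H](Cc1c(O)c(OC)cc(O[Si](C)(C)C)c1C=O)OC(C)=O | intermediate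
14 | (R)-1-(2-formyl-3,6-dihydroxy-5-methoxyphenyl)tridecan-2-yl acetate | CCCCCCCCCCC[C@H](Cc1c(O)c(OC)cc(O)c1C=O)OC(C)=O | target

**Step count**

Total: 7 steps. Longest linear sequence: 6 steps (1 → 2 → 3 → 6 → 7 → 8 → 14; step 6 is the side branch).

**Steps most likely to fail**

Step 7. The cycloaddition to a beta-alkyl ynal may be slower than hydrolysis or protodesilylation of the diene. Silyl transfer in the zwitterion may outrun ring closure and stop the reaction at an open-chain Michael adduct. The electron-rich hydroquinone may also be oxidised by air during work-up.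

The fallback builds the chain on a preformed benzene ring and adds the second para oxygen last; it sets out from epoxide 3 and returns at 14.
- Commercial 2-bromo-3-hydroxy-4-methoxybenzaldehyde (O=Cc1ccc(OC)c(O)c1Br) is protected with MOMCl and iPr2NEt in CH2Cl2 to 2-bromo-4-methoxy-3-(methoxymethoxy)benzaldehyde F1.
- F1 is converted with HC(OMe)3 and PPTS in MeOH into 2-bromo-1-(dimethoxymethyl)-4-methoxy-3-(methoxymethoxy)benzene F2.
- Bromine–lithium exchange with n-BuLi in THF at −78 °C gives [6-(dimethoxymethyl)-3-methoxy-2-(methoxymethoxy)phenyl]lithium F3.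
- F3 opens 3 at the CH2 terminus in the presence of BF3·OEt2 to give (R)-1-[6-(dimethoxymethyl)-3-methoxy-2-(methoxymethoxy)phenyl]tridecan-2-ol F4.
- Ac2O, pyridine and DMAP give (R)-1-[6-(dimethoxymethyl)-3-methoxy-2-(methoxymethoxy)phenyl]tridecan-2-yl acetate F5.
- Aqueous TFA in CH2Cl2 removes the acetal and the MOM group to give (R)-1-(6-formyl-2-hydroxy-3-methoxyphenyl)tridecan-2-yl acetate F6.
- Teuber oxidation of this para-unsubstituted guaiacol-type phenol with potassium nitrosodisulfonate (KSO3)2NO in buffered aqueous acetone should give (R)-1-(2-formyl-5-methoxy-3,6-dioxocyclohexa-1,4-dien-1-yl)tridecan-2-yl acetate F7.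
- Reduction of F7 with sodium dithionite Na2S2O4 in a two-phase system gives 14.

Step 5. Hydrolysis of an alkynyl acetal is slow because the triple bond destabilises the oxocarbenium ion. Forcing it may cleave the acetate, hydrate the alkyne, or lose the ynal through elimination of acetic acid and oligomerisation.

The fallback reaches the aldehyde by oxidation instead of hydrolysis; it sets out from epoxide 3 and returns at 8.
- Commercial tert-butyldimethyl(prop-2-yn-1-yloxy)silane (C#CCO[Si](C)(C)C(C)(C)C) is lithiated with n-BuLi to [3-(tert-butyldimethylsilyloxy)prop-1-yn-1-yl]lithium F8.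
- F8 opens 3 with BF3·OEt2 at −78 °C to give (R)-1-(tert-butyldimethylsilyloxy)hexadec-2-yn-5-ol F9.
- Acetylation gives (R)-1-(tert-butyldimethylsilyloxy)hexadec-2-yn-5-yl acetate F10.
- HF·pyridine in THF frees (R)-1-hydroxyhexadec-2-yn-5-yl acetate F11.
- Oxidation of the propargylic alcohol with manganese dioxide MnO2 in CH2Cl2 under neutral conditions gives 8.

Step 6. Deprotonation may compete at C3, silylation may occur on carbon, and the trimethylsilyl dienol ether may hydrolyse back to 9 during isolation, so that impure diene enters the key step.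

The fallback uses a diene that can be purified and removes the silyl group in a separate step; it sets out from 9 and returns at 14.
- Soft enolisation of 9 with TBSOTf and Et3N in CH2Cl2 at 0 °C gives tert-butyl[(4-methoxyfuran-2-yl)oxy]dimethylsilane F12, which is stable to chromatography on deactivated silica.
- Cycloaddition of F12 with 8 passes through (2R)-1-[4-(tert-butyldimethylsilyloxy)-3-formyl-6-methoxy-7-oxabicyclo[2.2.1]hepta-2,5-dien-2-yl]tridecan-2-yl acetate F13.
- F13 opens to the isolable (R)-1-[3-(tert-butyldimethylsilyloxy)-2-formyl-6-hydroxy-5-methoxyphenyl]tridecan-2-yl acetate F14.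
- HF·pyridine in THF at 0 °C, which spares the acetate, converts F14 into 14.

**Further compounds**

F1 | step 7 | 2-bromo-4-methoxy-3-(methoxymethoxy)benzaldehyde | O=Cc1ccc(OC)c(OCOC)c1Br
F2 | step 7 | 2-bromo-1-(dimethoxymethyl)-4-methoxy-3-(methoxymethoxy)benzene | COC(OC)c1ccc(OC)c(OCOC)c1Br
F3 | step 7 | [6-(dimethoxymethyl)-3-methoxy-2-(methoxymethoxy)phenyl]lithium | [Li]c1c(C(OC)OC)ccc(OC)c1OCOC
F4 | step 7 | (R)-1-[6-(dimethoxymethyl)-3-methoxy-2-(methoxymethoxy)phenyl]tridecan-2-ol | CCCCCCCCCCC[C@H](Cc1c(OCOC)c(OC)ccc1C(OC)OC)O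
F5 | step 7 | (R)-1-[6-(dimethoxymethyl)-3-methoxy-2-(methoxymethoxy)phenyl]tridecan-2-yl acetate | CCCCCCCCCCC[C@H](Cc1c(OCOC)c(OC)ccc1C(OC)OC)OC(C)=O
F6 | step 7 | (R)-1-(6-formyl-2-hydroxy-3-methoxyphenyl)tridecan-2-yl acetate | CCCCCCCCCCC[C@H](Cc1c(O)c(OC)ccc1C=O)OC(C)=O
F7 | step 7 | (R)-1-(2-formyl-5-methoxy-3,6-dioxocyclohexa-1,4-dien-1-yl)tridecan-2-yl acetate | CCCCCCCCCCC[C@H](CC1=C(C=O)C(=O)C=C(OC)C1=O)OC(C)=O
F8 | step 5 | [3-(tert-butyldimethylsilyloxy)prop-1-yn-1-yl]lithium | [Li]C#CCO[Si](C)(C)C(C)(C)C
F9 | step 5 | (R)-1-(tert-butyldimethylsilyloxy)hexadec-2-yn-5-ol | CCCCCCCCCCC[C@H](CC#CCO[Si](C)(C)C(C)(C)C)O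
F10 | step 5 | (R)-1-(tert-butyldimethylsilyloxy)hexadec-2-yn-5-yl acetate | CCCCCCCCCCC[C@H](CC#CCO[Si](C)(C)C(C)(C)C)OC(C)=O
F11 | step 5 | (R)-1-hydroxyhexadec-2-yn-5-yl acetate | CCCCCCCCCCC[C@H](CC#CCO)OC(C)=O
F12 | step 6 | tert-butyl[(4-methoxyfuran-2-yl)oxy]dimethylsilane | COc1cc(O[Si](C)(C)C(C)(C)C)oc1
F13 | step 6 | (2R)-1-[4-(tert-butyldimethylsilyloxy)-3-formyl-6-methoxy-7-oxabicyclo[2.2.1]hepta-2,5-dien-2-yl]tridecan-2-yl acetate | CCCCCCCCCCC[C@H](CC1=C(C=O)C2(O[Si](C)(C)C(C)(C)C)C=C(OC)C1O2)OC(C)=O
F14 | step 6 | (R)-1-[3-(tert-butyldimethylsilyloxy)-2-formyl-6-hydroxy-5-methoxyphenyl]tridecan-2-yl acetate | CCCCCCCCCCC[C@H](Cc1c(O)c(OC)cc(O[Si](C)(C)C(C)(C)C)c1C=O)OC(C)=O
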